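(The runs are simulated for an exercise, noise included.)

**In the flask.** Substrates and products together stay at what you charged. So on Saturday's run the left-handed side, substrate plus product, would hold at half if nothing crossed over. At 30.0 min it reads 52.8%, so substrate is crossing from right to left. Sunday's flask, at 10.0 min, reads 48.6% left-handed substrate and 2.0% left-handed product.

| setting | Sunday's | Saturday's | flask |
|---|---|---|---|
| left-handed substrate | 2 M | 2 M | 2.0 M |
| right-handed substrate | 2 M | 2 M | 2.0 M |
| gas | 76 mM (held) | 76 mM (held) | 76 mM (held) |
| free catalyst | 2 mM | 3 mM | 2.0 mM |
| remark | the very flask that is asked about, followed so far | run made earlier |  |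
| time |  |  | 80 min |

| run | time / min | left-handed product / % | right-handed product / % | left-handed substrate / % |
|---|---|---|---|---|
| Sunday's | 0.500 | 0.1 | 0 | 49.9 |
| Sunday's | 1.33 | 0.5 | 0 | 49.5 |
| Sunday's | 2.50 | 0.4 | 0 | 49.7 |
| Sunday's | 4.00 | 0.6 | 0 | 49.4 |
| Sunday's | 6.00 | 1.9 | 0 | 48.6 |
| Sunday's | 8.00 | 2.6 | 1.1 | 48.4 |
| Sunday's | 10.0 | 2.0 | 0.6 | 48.6 |
| Saturday's | 5.00 | 1.1 | 0.8 | 49.3 |
| Saturday's | 10.0 | 2.6 | 0.1 | 47.2 |
| Saturday's | 15.0 | 4.3 | 0 | 45.0 |
| Saturday's | 20.0 | 6.3 | 0 | 44.4 |
| Saturday's | 25.0 | 7.2 | 0 | 44.3 |
| Saturday's | 30.0 | 8.8 | 0.7 | 44.0 |

(scatter of a reading: 0.5 percentage points)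

1. excess of left-handed product over right-handed product in the product at 1.5 min
2. excess of left-handed product over right-handed product in the product at 80 min
3. part of the left-handed substrate and right-handed substrate charged together that has reacted at 80 min

- free catalyst is single-handed; left-handed substrate and right-handed substrate are mirror images of each other, charged as a racemate, each of them at the stated concentration
- at the start none of partner is dissolved
- steps under discussion: partner + free catalyst + left-handed substrate -> free catalyst + left-handed product; partner + free catalyst + right-handed substrate -> free catalyst + right-handed product; left-handed substrate <-> right-handed substrate; gas <-> partner; 2 free catalyst -> spent catalyst; partner <-> dormant form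
- an excess is the difference of the two amounts in percent of their sum
- an excess is below zero if the other one leads

**Work in logs.** Take the dose slope, the apparent order in catalyst: the change in log10 of left-handed product per unit change in log10 of the catalyst charge. The two runs at 10.0 min give 0.647. This is rough, since each reading is good to 0.5 percentage points. Saturday's run gives a time slope, the same change against log10 of time, of 1.11. Right-handed readings sit near the scatter, so I count conversion from left-handed product and read no excess from them.

**When you come.** From Saturday's last reading, log10 of product rises by 0.359, so expect about 20.1% reacted at 80 min. Leave the gas held at 76 mM, because both slopes were read there.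

**The check.** The forecast gives 94%, 93% and 13%, the last lower than my figure, allowing for “some catalyst loss or dormancy”. The flask gives 94.7%, 94.5% and 19.3%.

    partner + free catalyst + left-handed substrate → free catalyst + left-handed product (k = 4.72 /M²/s)
    partner + free catalyst + right-handed substrate → free catalyst + right-handed product (k = 0.127 /M²/s)
    left-handed substrate ⇌ right-handed substrate (k = 6.58 × 10⁻⁴ /s)
    gas ⇌ partner, rate k4*(csat - [partner]) (kL = 0.00342 /s)
    2 free catalyst → spent catalyst (k = 0.160 /M/s)
    partner ⇌ dormant form (K = 19.5, k = 5.29 × 10⁻⁴ /s)

**The neighbour.** Cut the catalyst to 0.500 mM and the dose slope takes 19.3% down to 7.87%. That neighbour flask actually reaches 13.6%, more than the slope says. Between these two flasks the slope comes to 0.254, lower than the reading. At 80.0 min the flask holds 0.491 mM free catalyst and the neighbour 0.283 mM, so a charge ratio of 4.00 has shrunk to 1.74.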